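Rings: A (hydroxy-oxepane), B (methylenecyclohexane), C (acetoxycyclohexane), D (oxepanone). The ring-B methine bearing the two-carbon bridge sits next to the C=CH2 carbon. With that carbon read as a masked ketone, the methine–CH2 bond is the α,β-bond of an enone. Because A/B and C/D are the same trans-fused perhydrobenzoxepine, one open-chain all-S diepoxy vinyl ketone serves twice. A first copy is folded into rings C/D carrying an allyl arm. The key cross-metathesis welds this bicycle to a second, still acyclic copy. 1,4-Hydrosilylation of the new enone gives a regiodefined silyl enol ether, and an epoxide-opening cascade then closes rings A and B.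

Key step: step 6

Assumption: pure (E)-geranylacetone and the L-fructose-derived enantiomer of the Shi ketone are taken as purchasable. The D-fructose catalyst gives R,R-epoxides, so its enantiomer is needed for the all-S series.

Step 1
Reactants: 1 (E)-geranylacetone
Product: 2 (5S,6S,9S)-5,6:9,10-diepoxy-6,10-dimethylundecan-2-one
Conditions: L-fructose-derived Shi ketone (0.5 equiv), KHSO5 (as 2KHSO5·KHSO4·K2SO4), K2CO3, aq Na2B4O7 buffer, Bu4NHSO4, MeCN–CH2(OMe)2, 0 °C
Reagents that add atoms: potassium peroxymonosulfate, [K+].[O-]S(=O)(=O)OO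
Why: Shi asymmetric epoxidation: the dioxirane formed from the L-fructose-derived ketone transfers oxygen to each electron-rich trisubstituted alkene through a spiro transition state, so that catalyst control alone sets the S,S (internal) and S (terminal) epoxide centres, while the methyl ketone of 1 is not oxidised under the buffered conditions.

Step 2
Reactants: 2 (5S,6S,9S)-5,6:9,10-diepoxy-6,10-dimethylundecan-2-one
Product: 5 (6S,7S,10S)-6,7:10,11-diepoxy-7,11-dimethyldodec-1-en-3-one, via Mannich base 3 (not isolated), via quaternary ammonium iodide 4 (not isolated)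
Conditions: LiN(iPr)2, THF, –78 °C; CH2=NMe2+ I–, –78 °C → rt; MeI, rt; aq NaHCO3, CH2Cl2, rt
Reagents that add atoms: Eschenmoser salt (N,N-dimethylmethyleneiminium iodide), C=[N+](C)C.[I-]; iodomethane, CI (its methyl group stays only in 4)
Why: α-Methylenation by a Mannich reaction and Hofmann-type elimination: the hindered amide base removes a proton from the less substituted methyl side under kinetic control, the enolate adds to the iminium salt, and the quaternised amine leaves by E1cB under bicarbonate, conditions that leave the trisubstituted epoxides and their stereocentres untouched.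

Step 3
Reactants: 5 (6S,7S,10S)-6,7:10,11-diepoxy-7,11-dimethyldodec-1-en-3-one
Product: 6 (4Z,8S,9S,12S)-8,9:12,13-diepoxy-9,13-dimethyl-5-(triethylsilyloxy)tetradeca-1,4-diene
Conditions: CH2=CHMgBr, CuBr·SMe2 (10 mol %), Et3SiCl, DMPU, THF, –78 °C; Et3N, then cold aq NaHCO3
Reagents that add atoms: vinylmagnesium bromide, C=C[Mg]Br; chlorotriethylsilane, CC[Si](Cl)(CC)CC
Why: Chlorosilane-accelerated, copper-catalysed conjugate addition of a vinyl Grignard reagent: 1,4-addition to the s-cis vinyl ketone outruns any attack on the hindered epoxides at –78 °C and the enolate is silylated as it forms, which fixes the enol ether on the side of the new allyl group and mainly as the Z isomer; no stereocentre is formed.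

Step 4
Reactants: 6 (4Z,8S,9S,12S)-8,9:12,13-diepoxy-9,13-dimethyl-5-(triethylsilyloxy)tetradeca-1,4-diene
Product: 7 (3S,5aS,6S,9aS)-6-allyl-2,2,5a-trimethyl-3-(triethylsilyloxy)perhydro-1-benzoxepin-7-one (trans-fused rings C/D)
Conditions: Et3SiOTf (0.2 equiv), 2,6-di-tert-butyl-4-methylpyridine (0.3 equiv), CH2Cl2, –78 °C
Reagents that add atoms: none
Why: Silyl-triflate-initiated tandem oxa-/carbacyclisation of a 1,5-diepoxide terminated by a silyl enol ether: silylation of the terminal epoxide lets the internal epoxide oxygen open it at its tertiary carbon, the bicyclic epoxonium ion is then opened with inversion at its tertiary carbon by the enol ether through a chair, so the S,S-epoxide fixes the trans ring fusion, the Z enol ether places the allyl group equatorial (also the thermodynamic α-epimer), and the silyl triflate released from the enol ether carries the chain.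

Step 5
Reactants: 7 (3S,5aS,6S,9aS)-6-allyl-2,2,5a-trimethyl-3-(triethylsilyloxy)perhydro-1-benzoxepin-7-one
Product: 9 (3S,5aS,6S,7R,9aS)-6-allyl-2,2,5a,7-tetramethyl-3-(triethylsilyloxy)perhydro-1-benzoxepin-7-yl acetate, via lithium alkoxide 8 (not isolated)
Conditions: MeLi, Et2O–THF, –78 °C; then Ac2O, DMAP (cat.), –78 °C → rt
Reagents that add atoms: methyllithium, [Li]C; acetic anhydride, CC(=O)OC(C)=O
Why: 1,2-Addition of methyllithium followed by O-acylation of the alkoxide in the flask: the axial trajectory is blocked by the 1,3-diaxial angular methyl group, so the small nucleophile enters equatorially and sets the carbinol carbon with methyl equatorial and oxygen axial (7R), and the charged alkoxide is acetylated far more readily than the neutral hindered tertiary alcohol would be.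

Step 6
Reactants: 9 (3S,5aS,6S,7R,9aS)-6-allyl-2,2,5a,7-tetramethyl-3-(triethylsilyloxy)perhydro-1-benzoxepin-7-yl acetate; 5 (6S,7S,10S)-6,7:10,11-diepoxy-7,11-dimethyldodec-1-en-3-one
Product: 10 (3S,5aS,6S,7R,9aS)-6-[(2E,7S,8S,11S)-7,8:11,12-diepoxy-8,12-dimethyl-4-oxotridec-2-en-1-yl]-2,2,5a,7-tetramethyl-3-(triethylsilyloxy)perhydro-1-benzoxepin-7-yl acetate
Conditions: RuCl2(H2IMes)(=CH-2-iPrOC6H4) (second-generation Hoveyda–Grubbs catalyst, 5 mol %), 5 (2 equiv), CH2Cl2, 40 °C
Reagents that add atoms: none
Why: Olefin cross-metathesis (Chauvin mechanism): the ruthenium carbene engages the unhindered allyl terminus of 9 first, and the resulting alkylidene undergoes [2+2] cycloaddition and cycloreversion with the vinyl ketone 5, which releases ethene and forms the C=C bond between the former allyl CH and the α-carbon of the ketone. The closest known reaction type is the cross-metathesis of a rapidly reacting terminal alkene with an electron-poor alkyl vinyl ketone, which is cross-selective because the enone homodimerises only slowly and the product enone does not re-enter the cycle. The step closes no ring and creates no stereocentre; its only stereochemical element is the alkene geometry, which should be E under thermodynamic control and is erased in step 7 in any case. The selectivity needed is chemoselectivity, and it is secured because each partner holds a single metathesis-active alkene while the trisubstituted epoxides, the silyl ether and the tertiary acetate are inert to the catalyst. What the step buys is position: the carbonyl group sits one carbon away from the new bond, so later enol ether formation is regiodefined and the future ring-B methine becomes both the nucleophilic terminus of the cascade and a centre that can be corrected by equilibration.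

Step 7
Reactants: 10 E-enone from step 6
Product: 11 (3S,5aS,6S,7R,9aS)-6-[(3Z,7S,8S,11S)-4-(tert-butyldimethylsilyloxy)-7,8:11,12-diepoxy-8,12-dimethyltridec-3-en-1-yl]-2,2,5a,7-tetramethyl-3-(triethylsilyloxy)perhydro-1-benzoxepin-7-yl acetate
Conditions: tBuMe2SiH, Pt2[(CH2=CHSiMe2)2O]3 (Karstedt catalyst, 1 mol %), toluene, 40 °C
Reagents that add atoms: tert-butyldimethylsilane, C[SiH](C)C(C)(C)C
Why: Platinum-catalysed 1,4-hydrosilylation of an enone with a trialkylsilane: hydride is delivered to the β-carbon of the s-cis enone and silicon to oxygen, which should give only the enol ether that points toward the bridge and mainly its Z isomer, with no other alkene or reactive carbonyl group in 10 to compete.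

Step 8
Reactants: 11 Z-silyl enol ether from step 7
Product: 12 (3S,5aS,6S,7R,9aS)-6-{2-[(3S,5aS,6S,9aS)-3-(tert-butyldimethylsilyloxy)-2,2,5a-trimethyl-7-oxoperhydro-1-benzoxepin-6-yl]ethyl}-2,2,5a,7-tetramethyl-3-(triethylsilyloxy)perhydro-1-benzoxepin-7-yl acetate
Conditions: tBuMe2SiOTf (0.3 equiv), 2,6-di-tert-butyl-4-methylpyridine (0.4 equiv), CH2Cl2, –78 °C
Reagents that add atoms: none
Why: Same silyl-triflate-initiated tandem oxa-/carbacyclisation as in step 4: ring A arises by attack of the internal epoxide oxygen on the tertiary carbon of the silylated terminal epoxide and ring B by six-membered chair closure of the Z enol ether onto the tertiary epoxonium carbon with inversion, so the epoxide centres dictate the trans A/B fusion and the bridge ends up equatorial at the new methine (also the thermodynamic epimer next to the ketone), while low temperature, the hindered pyridine and substoichiometric triflate should spare the tertiary acetate and the triethylsilyl ether.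

Step 9
Reactants: 12 tetracyclic ring-B ketone from step 8
Product: 13 (3S,5aS,6S,7R,9aS)-6-{2-[(3S,5aS,6R,9aS)-3-(tert-butyldimethylsilyloxy)-2,2,5a-trimethyl-7-methylideneperhydro-1-benzoxepin-6-yl]ethyl}-2,2,5a,7-tetramethyl-3-(triethylsilyloxy)perhydro-1-benzoxepin-7-yl acetate
Conditions: Ph3PCH3Br, KOtBu, THF, 0 °C → 45 °C
Reagents that add atoms: methyltriphenylphosphonium bromide, C[P+](c1ccccc1)(c1ccccc1)c1ccccc1.[Br-]
Why: Wittig methylenation: the unstabilised ylide converts the only ketone of 12 into the exocyclic methylene group, the hindered tertiary acetate and both silyl ethers being poor electrophiles for it, and any base-induced equilibration at the α-methine can only reinforce the equatorial (desired) configuration.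

Step 10
Reactants: 13 bis-silyl ether from step 9
Product: 15 (5aS,6S,7R,9aS)-6-{2-[(3S,5aS,6R,9aS)-3-(tert-butyldimethylsilyloxy)-2,2,5a-trimethyl-7-methylideneperhydro-1-benzoxepin-6-yl]ethyl}-2,2,5a,7-tetramethyl-3-oxoperhydro-1-benzoxepin-7-yl acetate, via free ring-D alcohol 14 (not isolated)
Conditions: IBX (4 equiv), wet DMSO, rt
Reagents that add atoms: none
Why: One-pot cleavage and oxidation of a triethylsilyl ether with IBX in DMSO: the more labile triethylsilyl ether is hydrolysed selectively while the tert-butyldimethylsilyl ether stays, and the liberated ring-D alcohol is oxidised at once to the ketone, which removes that stereocentre and differentiates the two otherwise identical oxepane carbinols.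

Step 11
Reactants: 15 ring-D ketone from step 10
Product: 16 target, (5aS,6S,7R,9aS)-6-{2-[(3S,5aS,6R,9aS)-3-hydroxy-2,2,5a-trimethyl-7-methylideneperhydro-1-benzoxepin-6-yl]ethyl}-2,2,5a,7-tetramethyl-3-oxoperhydro-1-benzoxepin-7-yl acetate
Conditions: HF·pyridine, pyridine–THF, 0 °C → rt
Reagents that add atoms: none
Why: Fluoride-induced desilylation driven by the strong Si–F bond: buffered HF·pyridine should free the ring-A alcohol with retention at carbon and without touching the ketone, the tertiary acetate or the exocyclic alkene.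

Compound list
1 | (E)-geranylacetone | CC(=O)CC/C=C(C)/CCC=C(C)C | starting material
2 | (5S,6S,9S)-5,6:9,10-diepoxy-6,10-dimethylundecan-2-one | CC(=O)CC[C@@H]1O[C@@]1(C)CC[C@@H]1OC1(C)C | intermediate
3 | Mannich base, (6S,7S,10S)-1-(dimethylamino)-6,7:10,11-diepoxy-7,11-dimethyldodecan-3-one | CN(C)CCC(=O)CC[C@@H]1O[C@@]1(C)CC[C@@H]1OC1(C)C | intermediate
4 | N-methyl quaternary ammonium iodide of 3 | C[N+](C)(C)CCC(=O)CC[C@@H]1O[C@@]1(C)CC[C@@H]1OC1(C)C.[I-] | intermediate
5 | (6S,7S,10S)-6,7:10,11-diepoxy-7,11-dimethyldodec-1-en-3-one | C=CC(=O)CC[C@@H]1O[C@@]1(C)CC[C@@H]1OC1(C)C | intermediate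
6 | (4Z,8S,9S,12S)-8,9:12,13-diepoxy-9,13-dimethyl-5-(triethylsilyloxy)tetradeca-1,4-diene | C=CC/C=C(\O[Si](CC)(CC)CC)CC[C@@H]1O[C@@]1(C)CC[C@@H]1OC1(C)C | intermediate
7 | (3S,5aS,6S,9aS)-6-allyl-2,2,5a-trimethyl-3-(triethylsilyloxy)perhydro-1-benzoxepin-7-one | C=CC[C@H]1[C@]2(C)CC[C@H](O[Si](CC)(CC)CC)C(C)(C)O[C@H]2CCC1=O | intermediate
8 | lithium (7R)-alkoxide from methyl addition to 7 | C=CC[C@H]1[C@]2(C)CC[C@H](O[Si](CC)(CC)CC)C(C)(C)O[C@H]2CC[C@@]1(C)[O-].[Li+] | intermediate
9 | (3S,5aS,6S,7R,9aS)-6-allyl-2,2,5a,7-tetramethyl-3-(triethylsilyloxy)perhydro-1-benzoxepin-7-yl acetate | C=CC[C@H]1[C@]2(C)CC[C@H](O[Si](CC)(CC)CC)C(C)(C)O[C@H]2CC[C@@]1(C)OC(C)=O | intermediate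
10 | E-enone joining rings C/D to the open-chain diepoxide | O=C(CC[C@@H]1O[C@@]1(C)CC[C@@H]1OC1(C)C)/C=C/C[C@H]1[C@]2(C)CC[C@H](O[Si](CC)(CC)CC)C(C)(C)O[C@H]2CC[C@@]1(C)OC(C)=O | intermediate
11 | Z-tert-butyldimethylsilyl enol ether of the saturated ketone derived from 10 | CC(C)(C)[Si](C)(C)O/C(CC[C@@H]1O[C@@]1(C)CC[C@@H]1OC1(C)C)=C\CC[C@H]1[C@]2(C)CC[C@H](O[Si](CC)(CC)CC)C(C)(C)O[C@H]2CC[C@@]1(C)OC(C)=O | intermediate
12 | tetracyclic ring-B ketone (ring A OTBS, ring D OTES) | O=C1CC[C@@H]2OC(C)(C)[C@@H](O[Si](C)(C)C(C)(C)C)CC[C@@]2(C)[C@@H]1CC[C@H]1[C@]2(C)CC[C@H](O[Si](CC)(CC)CC)C(C)(C)O[C@H]2CC[C@@]1(C)OC(C)=O | intermediate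
13 | ring-B exocyclic methylene compound (ring A OTBS, ring D OTES) | C=C1CC[C@@H]2OC(C)(C)[C@@H](O[Si](C)(C)C(C)(C)C)CC[C@@]2(C)[C@@H]1CC[C@H]1[C@]2(C)CC[C@H](O[Si](CC)(CC)CC)C(C)(C)O[C@H]2CC[C@@]1(C)OC(C)=O | intermediate
14 | free ring-D (3S)-alcohol (ring A OTBS) | C=C1CC[C@@H]2OC(C)(C)[C@@H](O[Si](C)(C)C(C)(C)C)CC[C@@]2(C)[C@@H]1CC[C@H]1[C@]2(C)CC[C@H](O)C(C)(C)O[C@H]2CC[C@@]1(C)OC(C)=O | intermediate
15 | ring-D ketone (ring A OTBS) | C=C1CC[C@@H]2OC(C)(C)[C@@H](O[Si](C)(C)C(C)(C)C)CC[C@@]2(C)[C@@H]1CC[C@H]1[C@]2(C)CCC(=O)C(C)(C)O[C@H]2CC[C@@]1(C)OC(C)=O | intermediate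
16 | CNP0148623.1 | C=C1CC[C@@H]2OC(C)(C)[C@@H](O)CC[C@@]2(C)[C@@H]1CC[C@H]1[C@]2(C)CCC(=O)C(C)(C)O[C@H]2CC[C@@]1(C)OC(C)=O | target

Total step count: 11. Compound 5 is made once and used in steps 3 and 6.
Longest linear sequence: 11 steps (1 → 2 → 5 → 6 → 7 → 9 → 10 → 11 → 12 → 13 → 15 → 16).

Steps most likely to fail

Step 8. The silyl triflate may ionise or eliminate the tertiary acetate. The enol ether may be lost by protodesilylation before it cyclises. The epoxonium ion may also open at the wrong carbon or by proton loss. The fallback changes the protecting-group logic so that no ionisable ester is present during the cascade.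
- It sets out from 7: methyllithium addition is quenched with water and should give the tertiary alcohol F1.
- Cross-metathesis of F1 with 5 under the conditions of step 6 should give the hydroxy enone F2.
- Platinum-catalysed hydrosilylation should give the silyl enol ether F3.
- The cascade should give the hydroxy ketone F4.
- Acetylation of F4 (Ac2O, DMAP, Et3N, 60 °C) brings the sequence back to the route at 12.

Step 5. Methyllithium may enolise the α-allyl ketone instead of adding to it, and the very hindered axial alkoxide may be acylated only slowly. The fallback replaces carbanion addition by methylene transfer and hydride opening.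
- It sets out from 7: Corey–Chaykovsky reaction with dimethylsulfonium methylide (Me3S+ I–, NaH, DMSO–THF) should attack equatorially for the same steric reason and give the spiro-epoxide F5 with axial oxygen.
- LiBHEt3 should open F5 at its CH2 terminus.
- This returns to the route at the lithium alkoxide 8, which is acetylated in the flask as before.

Step 2. Kinetic deprotonation may be incompletely regioselective, and the vinyl ketone may polymerise or add amine during quaternisation and elimination. The fallback is an aldol–dehydration sequence that stores the enone in masked form.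
- It sets out from 2: the lithium enolate is treated with monomeric formaldehyde and should give the β-hydroxy ketone F6, which can be purified and kept.
- MsCl and Et3N convert F6 into the mesylate F7.
- F7 eliminates in the same flask just before use and comes back to the route at 5.

Further compounds
F1 | step 8 | (3S,5aS,6S,7R,9aS)-6-allyl-2,2,5a,7-tetramethyl-3-(triethylsilyloxy)perhydro-1-benzoxepin-7-ol | C=CC[C@H]1[C@]2(C)CC[C@H](O[Si](CC)(CC)CC)C(C)(C)O[C@H]2CC[C@@]1(C)O
F2 | step 8 | E-enone as 10 with free tertiary alcohol | O=C(CC[C@@H]1O[C@@]1(C)CC[C@@H]1OC1(C)C)/C=C/C[C@H]1[C@]2(C)CC[C@H](O[Si](CC)(CC)CC)C(C)(C)O[C@H]2CC[C@@]1(C)O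
F3 | step 8 | Z-silyl enol ether as 11 with free tertiary alcohol | CC(C)(C)[Si](C)(C)O/C(CC[C@@H]1O[C@@]1(C)CC[C@@H]1OC1(C)C)=C\CC[C@H]1[C@]2(C)CC[C@H](O[Si](CC)(CC)CC)C(C)(C)O[C@H]2CC[C@@]1(C)O
F4 | step 8 | tetracyclic ring-B ketone as 12 with free tertiary alcohol | O=C1CC[C@@H]2OC(C)(C)[C@@H](O[Si](C)(C)C(C)(C)C)CC[C@@]2(C)[C@@H]1CC[C@H]1[C@]2(C)CC[C@H](O[Si](CC)(CC)CC)C(C)(C)O[C@H]2CC[C@@]1(C)O
F5 | step 5 | spiro-epoxide at the ring-C carbonyl carbon of 7 (oxygen axial) | C=CC[C@H]1[C@]2(C)CC[C@H](O[Si](CC)(CC)CC)C(C)(C)O[C@H]2CC[C@]13CO3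
F6 | step 2 | (6S,7S,10S)-6,7:10,11-diepoxy-1-hydroxy-7,11-dimethyldodecan-3-one | OCCC(=O)CC[C@@H]1O[C@@]1(C)CC[C@@H]1OC1(C)C
F7 | step 2 | methanesulfonate of F6 | CS(=O)(=O)OCCC(=O)CC[C@@H]1O[C@@]1(C)CC[C@@H]1OC1(C)C
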